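## Retrosynthetic overview

1. Dichamanetin ⇒ open ring C at the O1–C2 bond to the achiral, unprotected 3′,5′-bis(2-hydroxybenzyl)-2′,4′,6′-trihydroxychalcone. In the forward direction a catalytic enantioselective, chalcone-isomerase-type 6-endo oxa-Michael closure is the last step, the only ring-forming step, and sets C2.
2. Chalcone ⇒ Claisen–Schmidt disconnection to 3,5-bis(2-hydroxybenzyl)phloroacetophenone and benzaldehyde.
3. That ketone ⇒ two aryl–CH2 bonds, made by double o-quinone methide C-benzylation of phloroacetophenone with 2-hydroxybenzyl alcohol. Benzylation is placed before ring closure so the racemisable flavanone never meets Lewis acid or strong base.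
4. Ring order: rings A and B and both hydroxybenzyl rings are bought; ring C is made last; no protecting groups.

Which pseudoenantiomer of the thiourea gives the 2S enantiomer is not assigned in advance; the first run is checked by CD (2S-flavanones: positive Cotton effect near 330 nm, negative near 290 nm).

## Route

Step 1
Reactants: 1 2′,4′,6′-trihydroxyacetophenone (phloroacetophenone, dried from its monohydrate); 2 2-hydroxybenzyl alcohol (salicyl alcohol, 2.4 equiv)
Product: 5 3,5-bis(2-hydroxybenzyl)-2,4,6-trihydroxyacetophenone, via o-quinone methide 3 (not isolated), via mono-benzyl ketone 4 (not isolated)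
Conditions: ZnCl2 (4 equiv), 1,4-dioxane, 60 °C, Ar, slow addition of 2
Reagents that add atoms: 2-hydroxybenzyl alcohol (2), OCc1ccccc1O
Why: ZnCl2 ionises the benzylic alcohol of 2 to the zinc-bound o-quinone methide 3, which is trapped in a Friedel–Crafts-type conjugate addition by the only two nucleophilic ring carbons of the acylphloroglucinol (C3 and C5), so exhaustive benzylation can give only one constitution and no stereocentre is formed.

Step 2
Reactants: 5 3,5-bis(2-hydroxybenzyl)-2,4,6-trihydroxyacetophenone; 6 benzaldehyde (3 equiv)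
Product: 8 (E)-3′,5′-bis(2-hydroxybenzyl)-2′,4′,6′-trihydroxychalcone, via aldol adduct 7 (not isolated)
Conditions: KOH (50% aq, 20 equiv), EtOH, degassed, Ar, 0 °C → rt, 48 h; then cold 1 M HCl to pH 2–3, fast extraction
Reagents that add atoms: benzaldehyde (6), O=Cc1ccccc1
Why: Claisen–Schmidt aldol condensation (E1cB dehydration of 7 gives the E-enone), in which the blocked ring positions of 5 leave the methyl ketone as the only site for benzaldehyde and the excess strong base holds the product as the open chalcone polyphenolate (flavanones ring-open under these conditions), so cold acidification returns achiral 8 and no stereocentre is formed.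

Step 3
Reactants: 8 (E)-3′,5′-bis(2-hydroxybenzyl)-2′,4′,6′-trihydroxychalcone
Product: 9 dichamanetin [(2S)-5,7-dihydroxy-6,8-bis(2-hydroxybenzyl)-2-phenylchroman-4-one]
Conditions: N-[3,5-bis(trifluoromethyl)phenyl]thiourea of 9-amino-9-deoxy-epi-quinidine or 9-amino-9-deoxy-epi-quinine (the pseudoenantiomer that delivers the 2S configuration, C29H28F6N4OS, 10 mol%), PhCl/THF 9:1, −20 °C, Ar, stopped at full conversion; then 0.5 M HCl wash, recrystallise
Reagents that add atoms: none
Why: Proposed new method: the quinuclidine nitrogen of the catalyst takes up a proton from the acylphloroglucinol (pKa about 8) to give a chiral ammonium phenoxide ion pair while the thiourea hydrogen-bonds the enone carbonyl, so the 2′-oxygen (either ortho oxygen, the two being equivalent by aryl rotation) adds 6-endo-trig to one face of Cβ and the ammonium then protonates the enolate at C3, which fixes C2 as S; the 5-OH···O=C hydrogen bond of the product makes closure downhill, so the racemising retro-Michael is slow at −20 °C, and no achiral base is present to carry a background reaction; the closest known reaction type is the cinchona-alkaloid- and cinchona-thiourea-catalysed intramolecular oxa-Michael cyclisation of 2′-hydroxychalcones, o-tigloylphenols and 2′-hydroxy alkylidene β-ketoesters to chromanones and flavanones, the small-molecule counterpart of chalcone isomerase.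

## Compound list

1 | 2′,4′,6′-trihydroxyacetophenone (phloroacetophenone; sold as the monohydrate) | CC(=O)c1c(O)cc(O)cc1O | starting material
2 | 2-hydroxybenzyl alcohol (salicyl alcohol) | OCc1ccccc1O | starting material
3 | o-quinone methide, 6-methylidenecyclohexa-2,4-dien-1-one (zinc-bound, not isolated) | C=C1C=CC=CC1=O | intermediate
4 | 1-[2,4,6-trihydroxy-3-(2-hydroxybenzyl)phenyl]ethanone (mono-benzyl ketone, not isolated) | CC(=O)c1c(O)cc(O)c(Cc2ccccc2O)c1O | intermediate
5 | 1-[2,4,6-trihydroxy-3,5-bis(2-hydroxybenzyl)phenyl]ethanone | CC(=O)c1c(O)c(Cc2ccccc2O)c(O)c(Cc2ccccc2O)c1O | intermediate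
6 | benzaldehyde | O=Cc1ccccc1 | starting material
7 | 3-hydroxy-3-phenyl-1-[2,4,6-trihydroxy-3,5-bis(2-hydroxybenzyl)phenyl]propan-1-one (racemic aldol adduct, not isolated) | O=C(CC(O)c1ccccc1)c1c(O)c(Cc2ccccc2O)c(O)c(Cc2ccccc2O)c1O | intermediate
8 | (E)-3-phenyl-1-[2,4,6-trihydroxy-3,5-bis(2-hydroxybenzyl)phenyl]prop-2-en-1-one (achiral chalcone) | O=C(/C=C/c1ccccc1)c1c(O)c(Cc2ccccc2O)c(O)c(Cc2ccccc2O)c1O | intermediate
9 | dichamanetin, (2S)-5,7-dihydroxy-6,8-bis[(2-hydroxyphenyl)methyl]-2-phenyl-2,3-dihydro-4H-chromen-4-one | O=C1C[C@@H](c2ccccc2)Oc2c(Cc3ccccc3O)c(O)c(Cc3ccccc3O)c(O)c21 | target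

## Step count and risks

Total step count: 3. Longest linear sequence: 3 steps (1 → 5 → 8 → 9).

Steps most likely to fail, most risky first:

**Step 3.** The risks are modest enantioselectivity on a pentaphenolic substrate and loss of ee through reversible ring opening. The fallback moves stereocontrol from the catalyst to separation with recycling; it sets out from 8 and comes back at 9. Chalcone 8 is closed without stereocontrol (NaOAc, EtOH, 60 °C) to racemic dichamanetin, that is 9 together with (2R)-dichamanetin F6. Preparative chromatography on silica-supported cellulose tris(3,5-dimethylphenylcarbamate) gives 9. F6 is returned to 8 by retro-oxa-Michael ring opening in cold degassed 50% aqueous KOH and fast cold acidification, so the wrong enantiomer is recycled.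

**Step 2.** The risks are poor enolisation of the polyphenolate of 5, Cannizzaro loss of 6, and partial closure to racemic flavanone on acidification. The fallback masks the phenols so that an ordinary mono-phenolate ketone is condensed; it sets out from 5 and comes back at 8. Ketone 5 with MOMCl (5 equiv) and i-Pr2NEt in CH2Cl2 gives the tetrakis(methoxymethyl) ether F3, in which the chelated 2-OH stays free. KOH in EtOH at rt with 6 takes F3 through the protected aldol adduct F4 to the protected chalcone F5. HCl (3 M) in MeOH at rt removes the four MOM groups and gives 8; any flavanone formed there is racemic and is reopened to 8 with cold aqueous KOH.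

**Step 1.** The risks are self-condensation of 2 to phenolic oligomers and an incomplete second benzylation. The fallback uses a protected benzylic cation in place of the o-quinone methide; it sets out from 1 and comes back at 5. Ketone 1 with 2-methoxybenzyl alcohol (2.3 equiv) and TsOH·H2O (10 mol%) in 1,1,1,3,3,3-hexafluoropropan-2-ol at 40 °C undergoes Friedel–Crafts benzylation through the mono(2-methoxybenzyl) ketone F1 to the bis(2-methoxybenzyl) ketone F2. BBr3 in CH2Cl2 (−78 → 0 °C) then cleaves both methyl ethers and gives 5.

## Further compounds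

F1 | step 1 | 1-[2,4,6-trihydroxy-3-(2-methoxybenzyl)phenyl]ethanone | CC(=O)c1c(O)cc(O)c(Cc2ccccc2OC)c1O
F2 | step 1 | 1-[2,4,6-trihydroxy-3,5-bis(2-methoxybenzyl)phenyl]ethanone | CC(=O)c1c(O)c(Cc2ccccc2OC)c(O)c(Cc2ccccc2OC)c1O
F3 | step 2 | 1-{2-hydroxy-4,6-bis(methoxymethoxy)-3,5-bis[2-(methoxymethoxy)benzyl]phenyl}ethanone | CC(=O)c1c(O)c(Cc2ccccc2OCOC)c(OCOC)c(Cc2ccccc2OCOC)c1OCOC
F4 | step 2 | 3-hydroxy-1-{2-hydroxy-4,6-bis(methoxymethoxy)-3,5-bis[2-(methoxymethoxy)benzyl]phenyl}-3-phenylpropan-1-one (racemic) | O=C(CC(O)c1ccccc1)c1c(O)c(Cc2ccccc2OCOC)c(OCOC)c(Cc2ccccc2OCOC)c1OCOC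
F5 | step 2 | (E)-1-{2-hydroxy-4,6-bis(methoxymethoxy)-3,5-bis[2-(methoxymethoxy)benzyl]phenyl}-3-phenylprop-2-en-1-one | O=C(/C=C/c1ccccc1)c1c(O)c(Cc2ccccc2OCOC)c(OCOC)c(Cc2ccccc2OCOC)c1OCOC
F6 | step 3 | (2R)-dichamanetin, (2R)-5,7-dihydroxy-6,8-bis[(2-hydroxyphenyl)methyl]-2-phenyl-2,3-dihydro-4H-chromen-4-one | O=C1C[C@H](c2ccccc2)Oc2c(Cc3ccccc3O)c(O)c(Cc3ccccc3O)c(O)c21
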